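The plan rests on opening ring D at d1–d2. Ring D is a resorcinol with its hydroxyls on d3 and d5. Its neighbouring fusion carbons, d1 on furan carbon C3 and d6 on the aryl-bearing methine Ca, are shared with the seven-membered ring. This is the oxygen pattern of a folded 1,3,5-triketone. One base-mediated aldol, dehydration and enolisation converts the d6-acetoacetyl benzocycloheptenone into the free resorcinol. That precursor already holds ring A, both trans-dihydrobenzofurans and all five stereocentres. Ca, C2 and C3' are set by chiral rhodium catalysts, and C3 and C2' follow by equilibration. All other phenols travel as benzyl ethers, so the last step is a neutral hydrogenolysis.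

Key step: step 15

**Labels.**
- Ring A is the central benzene: a1 bears Cb (CH2), a2 bears C3, a3 carries the O of furan 1, a4 is H, a5 carries the O of furan 2, a6 bears C3'.
- Furan 1 is O–C2(aryl)–C3 on a3/a2.
- Furan 2 is O–C2'(aryl)–C3'(3,5-dioxyaryl) on a5/a6.
- Ca is the aryl-bearing methine next to Cb.
- Ring D is d1 (on C3), d2, d3 (OH), d4, d5 (OH), d6 (on Ca).
- The seven-membered ring is Ca–Cb–a1–a2–C3–d1–d6.

**Stereochemical remark.**
- In the target, furan 1 is (2S,3S) and furan 2 is (2'R,3'R), so the two rings have opposite sense.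
- Both insertions are therefore run to the same (2S,3R)-type cis ring. Furan 1 is then corrected at C3 with base, and furan 2 at C2' with acid.
- Ca is S in the target but R in the isolated intermediates that come before ring D is aromatic. This is a priority change only.

**Assumption.** The facial sense of each catalyst is taken from the closest simple substrates. (S)-BINAP–rhodium transfers aryl to the α-si face of E-enones, and R-configured phthalimido-carboxylate dirhodium catalysts give 2S-cis-2-aryl-dihydrobenzofurans. Both antipodes of each ligand are commercial, so any centre can be corrected on its own.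

Step 1
Reactants: 1 methyl 3,5-dihydroxyphenylacetate; 2 4-(benzyloxy)benzyl chloride (2.2 equiv)
Product: 3 methyl {3,5-bis[4-(benzyloxy)benzyloxy]phenyl}acetate
Conditions: K2CO3, n-Bu4NI (cat.), DMF, 60 °C
Reagents that add atoms: none
Why: Williamson ether synthesis, in which carbonate ionises only the two phenols (the arylacetate CH2 is far less acidic) and the iodide-activated benzylic chloride alkylates both, installing the ether CH2 groups that later become C2 and C2'.

Step 2
Reactants: 3 methyl {3,5-bis[4-(benzyloxy)benzyloxy]phenyl}acetate; 4 1-(triphenylphosphoranylidene)propan-2-one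
Product: 6 (E)-5-{3,5-bis[4-(benzyloxy)benzyloxy]phenyl}pent-3-en-2-one, via arylacetaldehyde 5 (not isolated)
Conditions: i-Bu2AlH (1.1 equiv), CH2Cl2, −78 °C; MeOH quench; then 4, −78 °C to rt
Reagents that add atoms: none
Why: Partial ester reduction stops at the aluminium hemiacetal, which releases the enolisable aldehyde 5 only in the presence of the stabilised ylide, so the Wittig reaction gives the E-enone without handling 5.

Step 3
Reactants: 6 (E)-enone; 7 4-(benzyloxy)phenylboronic acid (2 equiv)
Product: 8 (4R)-4-[4-(benzyloxy)phenyl]-5-{3,5-bis[4-(benzyloxy)benzyloxy]phenyl}pentan-2-one (Ca = C4)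
Conditions: [Rh(OH)((S)-binap)]2 (1.5 mol %), 1,4-dioxane/H2O 10:1, 35 °C
Reagents that add atoms: none
Why: Hayashi–Miyaura reaction (rhodium-catalysed asymmetric 1,4-addition), in which the (S)-BINAP aryl-rhodium species adds to the α-si face of the E-enone and sets Ca as R, while the mild base-free medium keeps the double bond from drifting into conjugation with ring A.

Step 4
Reactants: 8 (4R)-ketone
Product: 9 ethylene ketal of 8 (2-methyl-1,3-dioxolane; Ca R)
Conditions: TMSOCH2CH2OTMS, TMSOTf (5 mol %), CH2Cl2, −78 to −20 °C; pyridine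
Reagents that add atoms: 1,2-bis(trimethylsilyloxy)ethane, C[Si](C)(C)OCCO[Si](C)(C)C
Why: Noyori ketalisation under aprotic catalysis at low temperature masks the ketone against n-BuLi, hydrazine and the zinc enolate of later steps without cleaving the acid-sensitive 4-alkoxybenzyl aryl ethers.

Step 5
Reactants: 9 ketal
Product: 10 a2/a6-dibromide of 9 (Ca R)
Conditions: NBS (2.05 equiv), MeCN/CH2Cl2, 0 °C, dark
Reagents that add atoms: N-bromosuccinimide, O=C1CCC(=O)N1Br
Why: Electrophilic aromatic bromination, in which only ring A carries two mutually reinforcing ether oxygens and a2 and a6, each para to one of them, react before a4 (screened by both benzyloxy groups) and long before the mono-oxygenated rings.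

Step 6
Reactants: 10 dibromide; 11 methyl 3,5-bis(benzyloxy)benzoate
Product: 13 a6-[3,5-bis(benzyloxy)benzoyl] a2-bromo diaryl ketone (Ca R), via aryllithium 12 (not isolated)
Conditions: n-BuLi (1.0 equiv), THF, −78 °C; then 11, −78 to −30 °C; aq. NH4Cl
Reagents that add atoms: none
Why: Bromine–lithium exchange followed by acyl substitution, in which one equivalent of n-BuLi exchanges a single bromine (a2 and a6 are equivalent through rotation about a1–Cb, so one product results) and the doubly ortho-substituted aryllithium 12 adds only once because the crowded ketone resists a second addition.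

Step 7
Reactants: 13 diaryl ketone
Product: 14 hydrazone of 13
Conditions: N2H4·H2O (30 equiv), N2H4·HCl (0.2 equiv), n-BuOH, 120 °C, sealed tube
Reagents that add atoms: hydrazine (as hydrate), NN
Why: Hydrazone condensation, in which the small α-effect nucleophile in large excess with mild hydrazinium catalysis can reach the carbonyl group flanked by the a1 and a5 substituents, and the basic medium leaves ketal, ethers and aryl bromide untouched.

Step 8
Reactants: 14 hydrazone
Product: 16 cis-dihydrobenzofuran bromide (furan 2 closed; C2' S; C3' R; Ca R; a2–Br, a3 ether and ketal intact), via diaryldiazomethane 15 (not isolated)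
Conditions: MnO2 (10 equiv), CH2Cl2, rt, filter; Rh2(R-PTAD)4 (1 mol %), CH2Cl2, 0 °C
Reagents that add atoms: none
Why: Dehydrogenation gives diazo compound 15, whose donor/donor rhodium carbene undergoes 1,5 C–H insertion into the a5 ether CH2 (activated by oxygen and the 4-benzyloxyphenyl group, hence preferred over the crowded tertiary Ca–H), the chiral carboxylate cage fixing C3' as R and giving the kinetically favoured cis ring.

Step 9
Reactants: 16 bromide; 17 methyl bromoacetate
Product: 19 methyl a2-arylacetate (CH2CO2Me in place of Br; stereocentres as in 16), via zinc enolate 18 (not isolated)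
Conditions: 17, Zn dust (TMSCl-activated), THF, 40 °C; then 16, Pd2(dba)3 (2.5 mol %), XPhos (10 mol %), THF, 65 °C
Reagents that add atoms: none
Why: Negishi-type cross-coupling of a Reformatsky reagent, in which the bulky biarylphosphine allows oxidative addition and reductive elimination at the doubly ortho-substituted a2–Br and the almost neutral zinc enolate spares ketal and dihydrobenzofuran.

Step 10
Reactants: 19 arylacetate
Product: 20 methyl a2-aryldiazoacetate
Conditions: p-ABSA (1.5 equiv), DBU, MeCN, rt to 40 °C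
Reagents that add atoms: 4-acetamidobenzenesulfonyl azide, CC(=O)Nc1ccc(cc1)S(=O)(=O)N=[N+]=[N-]
Why: Regitz diazo transfer, in which DBU generates the arylacetate enolate, which takes up the two terminal nitrogen atoms of the sulfonyl azide and expels the sulfonamide.

Step 11
Reactants: 20 aryldiazoacetate
Product: 22 bis(dihydrobenzofuran) methyl ester with furan 1 trans (C2 S; C3 S) and furan 2 still cis (C2' S; C3' R; Ca R), via cis ester 21 (not isolated)
Conditions: Rh2(R-PTAD)4 (1 mol %), toluene, −40 °C; then NaOMe (0.3 equiv) in MeOH, rt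
Reagents that add atoms: none
Why: Donor/acceptor rhodium carbene 1,5 C–H insertion into the a3 ether CH2 gives cis ester 21 with C2 fixed as S by the catalyst, and methoxide then inverts only C3 through the ester enolate to the more stable trans ester, ring opening being the reverse of a disfavoured 5-endo-trig addition.

Step 12
Reactants: 22 ketal ester
Product: 23 all-trans keto ester (C2 S; C3 S; C2' R; C3' R; Ca R) with free methyl ketone
Conditions: CF3CO2H/CH2Cl2 1:10, H2O (5 equiv), 0 °C to rt
Reagents that add atoms: water, O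
Why: Acid hydrolysis frees the methyl ketone and the same acid reversibly ionises the C2'–O bond to the 4-benzyloxybenzyl cation, whose reclosure inverts C2' and gives the thermodynamically preferred trans ring with C3' untouched, while furan 1, already trans and deactivated by its ester, can only return to itself.

Step 13
Reactants: 23 keto ester
Product: 24 d6-acetyl benzocycloheptenone (β-diketone; d1 ketone next to C3; C2 S; C3 S; C2' R; C3' R; Ca R; d6 unfixed)
Conditions: KOt-Bu (2.2 equiv), THF, high dilution, 0 °C to rt; aq. NH4Cl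
Reagents that add atoms: none
Why: Dieckmann-type intramolecular Claisen condensation, in which under reversible deprotonation only attack of d6 on the C3 ester closes a seven-membered ring and gives an enolisable β-diketone whose potassium enolate is the thermodynamic sink, whereas adducts through C3 or the methyl group are non-enolisable or strained and revert.

Step 14
Reactants: 24 β-diketone; 25 N-methoxy-N-methylacetamide
Product: 27 d6-acetoacetyl benzocycloheptenone (1,3,5-triketone d1/d5/d3 with terminal methyl d2; stereocentres as in 24), via dilithium dienolate 26 (not isolated)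
Conditions: LiN(i-Pr)2 (2.5 equiv), THF, −78 to −20 °C; 25, −78 to 0 °C; aq. NH4Cl
Reagents that add atoms: none
Why: γ-Acylation of a β-diketone dianion, in which the second deprotonation takes the unhindered acetyl methyl group d4 rather than the tertiary C3–H, the terminal carbon of 26 is the most nucleophilic site, and the Weinreb amide holds the adduct as a chelate until work-up so that no second acylation occurs.

Step 15
Reactants: 27 triketone
Product: 29 pentabenzyl ether of the target with ring D as free resorcinol (Ca S; C2 S; C3 S; C2' R; C3' R), via aldol adduct 28 (not isolated)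
Conditions: KOH (1 M aq., 5 equiv), 1,4-dioxane, degassed, Ar, 45 °C; then cold 1 M HCl to pH 4
Reagents that add atoms: none
Why: Hydroxide first ionises the d4 methylene, which leaves the α-branched d1 carbonyl as a true ketone; proton exchange then supplies a small share of the d2 methyl enolate, which adds to d1 to give aldol 28, and E1cB loss of water followed by enolisation of the d3 and d5 carbonyls delivers the aromatic ring. The closest known reaction is the alkali-induced aldol cycloaromatisation of heptane-2,4,6-trione to orcinol, applied here to a triketone whose d1 and d6 are tied into a ring. Ring D closes in a favoured 6-(enolendo)-exo-trig mode, the seven-membered ring holding d1 within reach of the chain on d6. No stereocentre is created: d1 and d6 become sp2, Ca, C2, C2' and C3' carry no acidic hydrogen, and C3, which can enolise until d1 is aromatic, settles trans to the C2 aryl group, while opening of furan 1 would be the reverse of a disfavoured 5-endo-trig addition. The step needs C–C rather than C–O closure and attack by d2 rather than by C3: the 4-pyranone requires acid-promoted dehydration and is reopened by base, and the aldol from C3 onto d3 has a quaternary carbon, cannot aromatise and reverts. Dilute, oxygen-free hydroxide at moderate temperature is chosen to hold back retro-Claisen cleavage and oxidation of the product dianion.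

Step 16
Reactants: 29 pentabenzyl ether
Product: 30 CNP0136963.1 (target)
Conditions: H2 (1 atm), Pd/C (10 wt %), THF/MeOH 1:1, rt
Reagents that add atoms: none
Why: Catalytic hydrogenolysis cleaves the five primary benzyl aryl ethers faster than the hindered secondary ring C2–O and C2'–O bonds, touches no stereocentre and avoids the boron halides that are prone to open 2-aryl-dihydrobenzofurans.

**Compound list**
1 | methyl 3,5-dihydroxyphenylacetate | COC(=O)Cc1cc(O)cc(O)c1 | starting material
2 | 4-(benzyloxy)benzyl chloride | ClCc1ccc(OCc2ccccc2)cc1 | starting material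
3 | methyl {3,5-bis[4-(benzyloxy)benzyloxy]phenyl}acetate | COC(=O)Cc1cc(OCc2ccc(OCc3ccccc3)cc2)cc(OCc2ccc(OCc3ccccc3)cc2)c1 | intermediate
4 | 1-(triphenylphosphoranylidene)propan-2-one | CC(=O)C=P(c1ccccc1)(c1ccccc1)c1ccccc1 | starting material
5 | {3,5-bis[4-(benzyloxy)benzyloxy]phenyl}acetaldehyde (not isolated) | O=CCc1cc(OCc2ccc(OCc3ccccc3)cc2)cc(OCc2ccc(OCc3ccccc3)cc2)c1 | intermediate
6 | (E)-5-{3,5-bis[4-(benzyloxy)benzyloxy]phenyl}pent-3-en-2-one | CC(=O)/C=C/Cc1cc(OCc2ccc(OCc3ccccc3)cc2)cc(OCc2ccc(OCc3ccccc3)cc2)c1 | intermediate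
7 | 4-(benzyloxy)phenylboronic acid | OB(O)c1ccc(OCc2ccccc2)cc1 | starting material
8 | (4R)-4-[4-(benzyloxy)phenyl]-5-{3,5-bis[4-(benzyloxy)benzyloxy]phenyl}pentan-2-one | c6ccccc6COc1ccc([C@@H](CC(C)=O)Cc3cc(OCc4ccc(OCc6ccccc6)cc4)cc(OCc4ccc(OCc6ccccc6)cc4)c3)cc1 | intermediate
9 | ethylene ketal of 8 (Ca R) | c6ccccc6COc1ccc([C@@H](CC7(C)OCCO7)Cc3cc(OCc4ccc(OCc6ccccc6)cc4)cc(OCc4ccc(OCc6ccccc6)cc4)c3)cc1 | intermediate
10 | a2/a6-dibromide of 9 | c6ccccc6COc1ccc([C@@H](CC7(C)OCCO7)Cc3c(Br)c(OCc4ccc(OCc6ccccc6)cc4)cc(OCc4ccc(OCc6ccccc6)cc4)c3Br)cc1 | intermediate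
11 | methyl 3,5-bis(benzyloxy)benzoate | COC(=O)c1cc(OCc2ccccc2)cc(OCc2ccccc2)c1 | starting material
12 | a6-lithio a2-bromo arene (not isolated) | c6ccccc6COc1ccc([C@@H](CC7(C)OCCO7)Cc3c(Br)c(OCc4ccc(OCc6ccccc6)cc4)cc(OCc4ccc(OCc6ccccc6)cc4)c3[Li])cc1 | intermediate
13 | a6-[3,5-bis(benzyloxy)benzoyl] a2-bromo diaryl ketone | c6ccccc6COc1ccc([C@@H](CC7(C)OCCO7)Cc3c(Br)c(OCc4ccc(OCc6ccccc6)cc4)cc(OCc4ccc(OCc6ccccc6)cc4)c3C(=O)c3cc(OCc6ccccc6)cc(OCc6ccccc6)c3)cc1 | intermediate
14 | hydrazone of 13 | c6ccccc6COc1ccc([C@@H](CC7(C)OCCO7)Cc3c(Br)c(OCc4ccc(OCc6ccccc6)cc4)cc(OCc4ccc(OCc6ccccc6)cc4)c3C(=NN)c3cc(OCc6ccccc6)cc(OCc6ccccc6)c3)cc1 | intermediate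
15 | diaryldiazomethane from 14 (not isolated) | c6ccccc6COc1ccc([C@@H](CC7(C)OCCO7)Cc3c(Br)c(OCc4ccc(OCc6ccccc6)cc4)cc(OCc4ccc(OCc6ccccc6)cc4)c3C(=[N+]=[N-])c3cc(OCc6ccccc6)cc(OCc6ccccc6)c3)cc1 | intermediate
16 | cis-dihydrobenzofuran bromide (C2' S, C3' R, Ca R) | c6ccccc6COc1ccc([C@@H](CC7(C)OCCO7)Cc3c(Br)c(OCc4ccc(OCc6ccccc6)cc4)cc5c3[C@@H](c3cc(OCc6ccccc6)cc(OCc6ccccc6)c3)[C@@H](c3ccc(OCc6ccccc6)cc3)O5)cc1 | intermediate
17 | methyl bromoacetate | COC(=O)CBr | starting material
18 | bromo(2-methoxy-2-oxoethyl)zinc (not isolated) | COC(=O)C[Zn]Br | intermediate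
19 | methyl a2-arylacetate | c6ccccc6COc1ccc([C@@H](CC7(C)OCCO7)Cc3c(CC(=O)OC)c(OCc4ccc(OCc6ccccc6)cc4)cc5c3[C@@H](c3cc(OCc6ccccc6)cc(OCc6ccccc6)c3)[C@@H](c3ccc(OCc6ccccc6)cc3)O5)cc1 | intermediate
20 | methyl a2-aryldiazoacetate | c6ccccc6COc1ccc([C@@H](CC7(C)OCCO7)Cc3c(C(=[N+]=[N-])C(=O)OC)c(OCc4ccc(OCc6ccccc6)cc4)cc5c3[C@@H](c3cc(OCc6ccccc6)cc(OCc6ccccc6)c3)[C@@H](c3ccc(OCc6ccccc6)cc3)O5)cc1 | intermediate
21 | cis,cis bis(dihydrobenzofuran) ester (C2 S, C3 R, C2' S, C3' R, Ca R; not isolated) | c6ccccc6COc1ccc([C@@H](CC7(C)OCCO7)Cc3c4c(cc5c3[C@@H](c3cc(OCc6ccccc6)cc(OCc6ccccc6)c3)[C@@H](c3ccc(OCc6ccccc6)cc3)O5)O[C@H](c3ccc(OCc6ccccc6)cc3)[C@@H]4C(=O)OC)cc1 | intermediate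
22 | ester with furan 1 trans (C2 S, C3 S), furan 2 cis (C2' S, C3' R) | c6ccccc6COc1ccc([C@@H](CC7(C)OCCO7)Cc3c4c(cc5c3[C@@H](c3cc(OCc6ccccc6)cc(OCc6ccccc6)c3)[C@@H](c3ccc(OCc6ccccc6)cc3)O5)O[C@H](c3ccc(OCc6ccccc6)cc3)[C@H]4C(=O)OC)cc1 | intermediate
23 | all-trans keto ester (C2 S, C3 S, C2' R, C3' R, Ca R) | c6ccccc6COc1ccc([C@@H](CC(C)=O)Cc3c4c(cc5c3[C@@H](c3cc(OCc6ccccc6)cc(OCc6ccccc6)c3)[C@H](c3ccc(OCc6ccccc6)cc3)O5)O[C@H](c3ccc(OCc6ccccc6)cc3)[C@H]4C(=O)OC)cc1 | intermediate
24 | d6-acetyl benzocycloheptenone (drawn as diketone) | c6ccccc6COc1ccc([C@@H]2Cc3c4c(cc5c3[C@@H](c3cc(OCc6ccccc6)cc(OCc6ccccc6)c3)[C@H](c3ccc(OCc6ccccc6)cc3)O5)O[C@H](c3ccc(OCc6ccccc6)cc3)[C@H]4C(=O)C2C(C)=O)cc1 | intermediate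
25 | N-methoxy-N-methylacetamide | CC(=O)N(C)OC | starting material
26 | dilithium dienolate of 24 (not isolated) | [Li+].[Li+].c6ccccc6COc1ccc([C@@H]2Cc3c4c(cc5c3[C@@H](c3cc(OCc6ccccc6)cc(OCc6ccccc6)c3)[C@H](c3ccc(OCc6ccccc6)cc3)O5)O[C@H](c3ccc(OCc6ccccc6)cc3)[C@H]4C([O-])=C2C([O-])=C)cc1 | intermediate
27 | d6-acetoacetyl benzocycloheptenone (drawn as triketone) | c6ccccc6COc1ccc([C@@H]2Cc3c4c(cc5c3[C@@H](c3cc(OCc6ccccc6)cc(OCc6ccccc6)c3)[C@H](c3ccc(OCc6ccccc6)cc3)O5)O[C@H](c3ccc(OCc6ccccc6)cc3)[C@H]4C(=O)C2C(=O)CC(=O)C)cc1 | intermediate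
28 | aldol adduct (d1 carbinol, d1–d2 bond formed; not isolated) | c6ccccc6COc1ccc([C@@H]2Cc3c4c(cc5c3[C@@H](c3cc(OCc6ccccc6)cc(OCc6ccccc6)c3)[C@H](c3ccc(OCc6ccccc6)cc3)O5)O[C@H](c3ccc(OCc6ccccc6)cc3)[C@H]4C3(O)CC(=O)CC(=O)C32)cc1 | intermediate
29 | pentabenzyl ether with ring D as free resorcinol | c6ccccc6COc1ccc([C@@H]2Cc3c4c(cc5c3[C@@H](c3cc(OCc6ccccc6)cc(OCc6ccccc6)c3)[C@H](c3ccc(OCc6ccccc6)cc3)O5)O[C@H](c3ccc(OCc6ccccc6)cc3)[C@H]4c3cc(O)cc(O)c32)cc1 | intermediate
30 | CNP0136963.1 | Oc1ccc([C@@H]2Cc3c4c(cc5c3[C@@H](c3cc(O)cc(O)c3)[C@H](c3ccc(O)cc3)O5)O[C@H](c3ccc(O)cc3)[C@H]4c3cc(O)cc(O)c32)cc1 | target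

Total step count: 16. Longest linear sequence: 16 steps (1 to 30). All other building blocks are bought.

**Steps most likely to fail**

**Step 15.**
- What may go wrong: hydroxide may cleave the poorly enolised d1/d5 dicarbonyl unit by retro-Claisen attack. That would open the ring at d1–d6 or remove the side chain, and it could run faster than the weakly acidic methyl group forms the C–C bond. Acidification could also divert unreacted material into O-cyclisation.
- Fallback, from 27: the nucleophile is made more acidic instead of the base stronger.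
- Compound 27 is turned into its polyanion with excess LiN(i-Pr)2 (THF, −78 to 0 °C) and carboxylated with CO2 at the terminal carbon d2. This gives the 3,5,7-trioxo acid F1.
- In F1, d2 is a doubly activated methylene. The same d1–d2 aldol closure then runs in cold dilute KOH or hydrogencarbonate buffer and gives the 2,4-dihydroxybenzoic acid F2, with the carboxyl group on d2.
- Heating F2 in aqueous DMF removes the carboxyl group, which stands ortho and para to the two hydroxyls. The route is rejoined at 29.

**Step 7.**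
- What may go wrong: addition to the carbonyl carbon, screened from both faces by the a1 and a5 substituents, may be too slow. Prolonged heating could then bring reduction of the carbonyl group or loss of the benzylic ethers.
- Fallback, from 10: bromine–lithium exchange as in step 6 gives 12.
- Compound 12 is added to 3,5-bis(benzyloxy)benzonitrile F3, which is made from commercial 3,5-dihydroxybenzonitrile and benzyl bromide (K2CO3, DMF).
- A methanol quench gives the N–H diaryl ketimine F4.
- The C=N bond of F4, protonated under mild catalysis, is far more electrophilic than the ketone. It exchanges with hydrazine (N2H4·H2O, cat. AcOH, EtOH, 60 °C), and the route is rejoined at 14.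

**Step 14.**
- What may go wrong: the amide base may take the benzylic C3–H instead of a methyl hydrogen, or the dianion may merely enolise the acyl donor. In both cases 24 is returned.
- Fallback, from 24: heating with N,N-dimethylacetamide dimethyl acetal (toluene, 100 °C) condenses the acetyl methyl group under neutral conditions and gives the enaminone F5.
- Brief treatment with aqueous acetic acid in THF hydrolyses this vinylogous amide, and the route is rejoined at 27.

**Further compounds**
F1 | step 15 | 3,5,7-trioxo acid (27 carboxylated at d2) | c6ccccc6COc1ccc([C@@H]2Cc3c4c(cc5c3[C@@H](c3cc(OCc6ccccc6)cc(OCc6ccccc6)c3)[C@H](c3ccc(OCc6ccccc6)cc3)O5)O[C@H](c3ccc(OCc6ccccc6)cc3)[C@H]4C(=O)C2C(=O)CC(=O)CC(=O)O)cc1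
F2 | step 15 | ring D 2,4-dihydroxybenzoic acid (CO2H on d2) | c6ccccc6COc1ccc([C@@H]2Cc3c4c(cc5c3[C@@H](c3cc(OCc6ccccc6)cc(OCc6ccccc6)c3)[C@H](c3ccc(OCc6ccccc6)cc3)O5)O[C@H](c3ccc(OCc6ccccc6)cc3)[C@H]4c3c(C(=O)O)c(O)cc(O)c32)cc1
F3 | step 7 | 3,5-bis(benzyloxy)benzonitrile | N#Cc1cc(OCc2ccccc2)cc(OCc2ccccc2)c1
F4 | step 7 | N–H diaryl ketimine corresponding to 13 | c6ccccc6COc1ccc([C@@H](CC7(C)OCCO7)Cc3c(Br)c(OCc4ccc(OCc6ccccc6)cc4)cc(OCc4ccc(OCc6ccccc6)cc4)c3C(=N)c3cc(OCc6ccccc6)cc(OCc6ccccc6)c3)cc1
F5 | step 14 | d6-[3-(dimethylamino)but-2-enoyl] benzocycloheptenone (enaminone) | c6ccccc6COc1ccc([C@@H]2Cc3c4c(cc5c3[C@@H](c3cc(OCc6ccccc6)cc(OCc6ccccc6)c3)[C@H](c3ccc(OCc6ccccc6)cc3)O5)O[C@H](c3ccc(OCc6ccccc6)cc3)[C@H]4C(=O)C2C(=O)C=C(C)N(C)C)cc1
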